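The pyrrole ring is formed last, through N1–C5 and C2–C3. In that ring C2 bears the acyl group and C3 and C4 bear only hydrogen. C2 can therefore be the α-carbon of an N-tosyl α-amino ketone, while C3, C4 and C5 are the aldehyde carbon and the two alkyne carbons of a silyl-protected 4-hydroxybut-2-ynal. One carbonate-mediated operation adds the sulfonamide nitrogen to the alkyne and condenses the ketone α-carbon on the aldehyde. This should give the 2-acyl-5-(silyloxymethyl)-N-tosylpyrrole with the whole iso-branched chain in place. The precursor is an open-chain tosylaminomethyl ketone made from a bromo acid; two mild deprotections finish the synthesis.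

Key step: step 5

Remark: the target has no stereocentre, so no step has to set configuration. The N-sulfonyl group is removed before the O-silyl group, because a free alkoxide beside the N-tosyl group could take over the sulfonyl group (N-to-O transfer) and then ionise.

Step 1
Reactants: 1 15-bromopentadecanoic acid; 2 isopropylmagnesium chloride
Product: 4 16-methylheptadecanoic acid, via chloromagnesium 15-bromopentadecanoate 3 (not isolated)
Conditions: iPrMgCl (3 equiv), Li2CuCl4 (3 mol%), NMP (4 equiv), THF, −20 °C to rt; then 1 M HCl
Reagents that add atoms: none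
Why: Copper-catalysed Kochi-type cross-coupling of an alkyl Grignard reagent with a primary alkyl bromide: the first equivalent of Grignard reagent turns the acid into its inert magnesium carboxylate 3, and Li2CuCl4 with NMP at low temperature should let the secondary alkyl group transfer faster than β-hydride loss.

Step 2
Reactants: 4 16-methylheptadecanoic acid
Product: 7 1-bromo-17-methyloctadecan-2-one, via 16-methylheptadecanoyl chloride 5 (not isolated), via 1-diazo-17-methyloctadecan-2-one 6 (not isolated)
Conditions: (COCl)2, cat. DMF, CH2Cl2, 0 °C to rt, evaporate; CH2N2 (3 equiv), Et2O, 0 °C; then 48% aq HBr, 0 °C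
Reagents that add atoms: diazomethane C=[N+]=[N-]; hydrogen bromide Br
Why: Arndt–Eistert-type acylation of diazomethane by the acid chloride gives the diazoketone, and HBr then protonates the diazo carbon so that bromide displaces N2 (a standard bromomethyl ketone synthesis), which places the halogen only on the new terminal carbon and never on the chain side of the ketone.

Step 3
Reactants: 7 1-bromo-17-methyloctadecan-2-one; 8 4-methylbenzenesulfonamide
Product: 9 N-(17-methyl-2-oxooctadecyl)-4-methylbenzenesulfonamide
Conditions: TsNH2 (3 equiv), K2CO3 (1.5 equiv), acetone, rt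
Reagents that add atoms: none
Why: SN2 N-alkylation of the sulfonamide anion by a highly reactive α-bromo ketone, with the excess of TsNH2 keeping the mono-alkylated product from competing for a second molecule of 7.

Step 4
Reactants: 10 tert-butyldimethyl(prop-2-yn-1-yloxy)silane
Product: 13 4-(tert-butyldimethylsilyloxy)but-2-ynal, via lithium acetylide 11 (not isolated), via lithium aminoalkoxide 12 (not isolated)
Conditions: n-BuLi (1.05 equiv), THF, −78 °C; DMF (2 equiv), −78 to 0 °C; inverse quench into 10% aq KH2PO4/MTBE, 0 °C
Reagents that add atoms: N,N-dimethylformamide CN(C)C=O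
Why: Formylation of a lithium acetylide with DMF, in which the tetrahedral aminoalkoxide 12 holds the aldehyde masked until the buffered inverse quench releases the ynal without exposing it to free dimethylamine or strong base.

Step 5
Reactants: 9 N-(17-methyl-2-oxooctadecyl)-4-methylbenzenesulfonamide; 13 4-(tert-butyldimethylsilyloxy)but-2-ynal
Product: 16 1-[5-(tert-butyldimethylsilyloxymethyl)-1-tosylpyrrol-2-yl]-16-methylheptadecan-1-one, via aza-Michael enaminal 14 (not isolated), via hydroxypyrroline aldol 15 (not isolated)
Conditions: Cs2CO3 (1.2 equiv), 4 Å MS, MeCN, 0 °C to rt, slow addition of 13 (1.3 equiv)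
Reagents that add atoms: none
Why: Cs2CO3 deprotonates the sulfonamide N–H, which is far more acidic than either ketone α-position, and the nitrogen anion adds to the β-carbon of the ynal, the alkyne carbon that carries CH2OTBS, to give enaminal 14 (N1–C5), whose E and Z isomers should interconvert under the reversible basic conditions. The methylene between nitrogen and the ketone is then enolised and attacks the aldehyde carbon in a 5-exo-trig (enolexo) aldol closure that forms C2–C3 and the five-membered ring as hydroxypyrroline 15, and E1cB loss of water across C2–C3, driven by aromatisation, should deliver the N-tosylpyrrole. The closest known reaction type is the Kenner pyrrole synthesis and its acetylenic ketone variants, in which N-sulfonyl α-amino carbonyl compounds undergo aza-Michael addition and aldol condensation with conjugated carbonyl acceptors. No stereocentre is created in the product, since the two transient sp3 centres of 15 (C2 and C3) are erased on dehydration. The step needs the nitrogen to bond to the CH2OTBS-bearing alkyne carbon and the α-carbon to bond to the aldehyde; the polarisation of the ynal secures this, because the N-substituted sulfonamide can add to the CHO group only as a reversible hemiaminal, and a premature intermolecular aldol is likewise reversible or, if followed by N-cyclisation, converges on the same constitution. Closure through the chain-side α-carbon would require a seven-membered ring and is not expected to compete with the five-membered one.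

Step 6
Reactants: 16 1-[5-(tert-butyldimethylsilyloxymethyl)-1-tosylpyrrol-2-yl]-16-methylheptadecan-1-one
Product: 17 1-[5-(tert-butyldimethylsilyloxymethyl)-1H-pyrrol-2-yl]-16-methylheptadecan-1-one
Conditions: K2CO3 (3 equiv), MeOH/THF 3:1, rt to 40 °C
Reagents that add atoms: none
Why: Nucleophilic N-desulfonylation by methoxide at sulfur, easy here because the 2-acylpyrrolide is a good leaving group, while the primary TBS ether and the ketone are inert to carbonate in methanol; keeping the silyl ether on at this stage denies the sulfonyl group an alkoxide to migrate to.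

Step 7
Reactants: 17 1-[5-(tert-butyldimethylsilyloxymethyl)-1H-pyrrol-2-yl]-16-methylheptadecan-1-one
Product: 18 1-[5-(hydroxymethyl)-1H-pyrrol-2-yl]-16-methylheptadecan-1-one
Conditions: Bu4NF (1.5 equiv), AcOH (1.5 equiv), THF, 0 °C to rt
Reagents that add atoms: none
Why: Fluoride-induced desilylation driven by the strong Si–F bond, buffered with AcOH so that the 5-acyl-2-(hydroxymethyl)pyrrole, already stabilised against azafulvene formation by its acyl group, is not exposed to strong base.

Compound list

1 | 15-bromopentadecanoic acid | OC(=O)CCCCCCCCCCCCCCBr | starting material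
2 | isopropylmagnesium chloride | CC(C)[Mg]Cl | starting material
3 | chloromagnesium 15-bromopentadecanoate | Cl[Mg]OC(=O)CCCCCCCCCCCCCCBr | intermediate
4 | 16-methylheptadecanoic acid | CC(C)CCCCCCCCCCCCCCC(=O)O | intermediate
5 | 16-methylheptadecanoyl chloride | CC(C)CCCCCCCCCCCCCCC(=O)Cl | intermediate
6 | 1-diazo-17-methyloctadecan-2-one | CC(C)CCCCCCCCCCCCCCC(=O)C=[N+]=[N-] | intermediate
7 | 1-bromo-17-methyloctadecan-2-one | CC(C)CCCCCCCCCCCCCCC(=O)CBr | intermediate
8 | 4-methylbenzenesulfonamide | Cc1ccc(S(N)(=O)=O)cc1 | starting material
9 | N-(17-methyl-2-oxooctadecyl)-4-methylbenzenesulfonamide | CC(C)CCCCCCCCCCCCCCC(=O)CNS(=O)(=O)c1ccc(C)cc1 | intermediate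
10 | tert-butyldimethyl(prop-2-yn-1-yloxy)silane | C#CCO[Si](C)(C)C(C)(C)C | starting material
11 | lithium 3-(tert-butyldimethylsilyloxy)prop-1-yn-1-ide | [Li]C#CCO[Si](C)(C)C(C)(C)C | intermediate
12 | lithium 4-(tert-butyldimethylsilyloxy)-1-(dimethylamino)but-2-yn-1-olate | [Li]OC(N(C)C)C#CCO[Si](C)(C)C(C)(C)C | intermediate
13 | 4-(tert-butyldimethylsilyloxy)but-2-ynal | O=CC#CCO[Si](C)(C)C(C)(C)C | intermediate
14 | N-[(Z)-1-(tert-butyldimethylsilyloxy)-4-oxobut-2-en-2-yl]-N-(17-methyl-2-oxooctadecyl)-4-methylbenzenesulfonamide (N and CHO cis; forms together with its E isomer, which equilibrates) | CC(C)CCCCCCCCCCCCCCC(=O)CN(/C(CO[Si](C)(C)C(C)(C)C)=C\C=O)S(=O)(=O)c1ccc(C)cc1 | intermediate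
15 | 1-[5-(tert-butyldimethylsilyloxymethyl)-3-hydroxy-1-tosyl-2,3-dihydro-1H-pyrrol-2-yl]-16-methylheptadecan-1-one (racemic mixture of diastereomers at C2 and C3) | CC(C)CCCCCCCCCCCCCCC(=O)C1C(O)C=C(CO[Si](C)(C)C(C)(C)C)N1S(=O)(=O)c1ccc(C)cc1 | intermediate
16 | 1-[5-(tert-butyldimethylsilyloxymethyl)-1-tosylpyrrol-2-yl]-16-methylheptadecan-1-one | CC(C)CCCCCCCCCCCCCCC(=O)c1ccc(CO[Si](C)(C)C(C)(C)C)n1S(=O)(=O)c1ccc(C)cc1 | intermediate
17 | 1-[5-(tert-butyldimethylsilyloxymethyl)-1H-pyrrol-2-yl]-16-methylheptadecan-1-one | CC(C)CCCCCCCCCCCCCCC(=O)c1ccc(CO[Si](C)(C)C(C)(C)C)[nH]1 | intermediate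
18 | 1-[5-(hydroxymethyl)-1H-pyrrol-2-yl]-16-methylheptadecan-1-one (achiral) | CC(C)CCCCCCCCCCCCCCC(=O)c1ccc(CO)[nH]1 | target

Total step count: 7.
Longest linear sequence: 6 steps (steps 1, 2, 3, 5, 6 and 7 from compound 1); the ynal branch (step 4) joins at step 5.

Steps most likely to fail

Step 5. The ynal may oligomerise or be deprotonated at its propargylic position faster than the sulfonamide adds. The sequence may also stall at the hydroxypyrroline, or lose sulfinate in place of water. Partial loss of the N-tosyl group to the water set free would be harmless, since it gives 17. The fallback abandons ring construction and acylates a preformed pyrrole. It sets out from acid 4, which would be converted through its chloride 5 (oxalyl chloride, then pyridine-2-thiol, Et3N, CH2Cl2) into S-(pyridin-2-yl) 16-methylheptadecanethioate F1. Commercial 1H-pyrrole-2-carbaldehyde would be reduced with NaBH4 in MeOH to (1H-pyrrol-2-yl)methanol F2 and silylated at once (TBSCl, imidazole, DMF) to 2-[(tert-butyldimethylsilyloxy)methyl]-1H-pyrrole F3. MeMgCl in toluene/THF should convert F3 into chloromagnesium 2-[(tert-butyldimethylsilyloxy)methyl]pyrrol-1-ide F4. At −78 °C this should be C-acylated by F1 at its free α-position (C5) through a magnesium chelate with the pyridyl thioester, the established way to 2-acylpyrroles. That gives 17 directly, so the route is rejoined at 17 and step 6 is not needed.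

Step 3. The mono-alkylated sulfonamide may be alkylated a second time, or the bromo ketone may self-condense under base. The fallback uses a nitrogen nucleophile with a single N–H. It sets out from 7, which would alkylate tert-butyl tosylcarbamate (K2CO3, DMF, rt) to give tert-butyl N-(17-methyl-2-oxooctadecyl)-N-(4-methylphenyl)sulfonylcarbamate F5. CF3CO2H in CH2Cl2 then removes the tert-butoxycarbonyl group and returns the route at 9.

Step 1. The secondary alkylcopper intermediate may lose a β-hydride, so that the bromide is reduced or eliminated, and the Grignard reagent may homocouple. The resulting C15 acids would be hard to separate from the C18 acid. The fallback builds the iso terminus by olefination. It sets out from 1, which with PPh3 in refluxing MeCN should give (14-carboxytetradecyl)triphenylphosphonium bromide F6. NaN(SiMe3)2 (2.2 equiv) in THF would generate sodium 15-(triphenylphosphoranylidene)pentadecanoate F7. Wittig reaction of F7 with acetone should give 16-methylheptadec-15-enoic acid F8. Hydrogenation (H2, Pd/C, EtOAc) then returns the route at 4.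

Further compounds
F1 | step 5 | S-(pyridin-2-yl) 16-methylheptadecanethioate | CC(C)CCCCCCCCCCCCCCC(=O)Sc1ccccn1
F2 | step 5 | (1H-pyrrol-2-yl)methanol | OCc1ccc[nH]1
F3 | step 5 | 2-[(tert-butyldimethylsilyloxy)methyl]-1H-pyrrole | CC(C)(C)[Si](C)(C)OCc1ccc[nH]1
F4 | step 5 | chloromagnesium 2-[(tert-butyldimethylsilyloxy)methyl]pyrrol-1-ide | Cl[Mg]n1cccc1CO[Si](C)(C)C(C)(C)C
F5 | step 3 | tert-butyl N-(17-methyl-2-oxooctadecyl)-N-(4-methylphenyl)sulfonylcarbamate | CC(C)CCCCCCCCCCCCCCC(=O)CN(C(=O)OC(C)(C)C)S(=O)(=O)c1ccc(C)cc1
F6 | step 1 | (14-carboxytetradecyl)triphenylphosphonium bromide | OC(=O)CCCCCCCCCCCCCC[P+](c1ccccc1)(c1ccccc1)c1ccccc1.[Br-]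
F7 | step 1 | sodium 15-(triphenylphosphoranylidene)pentadecanoate | [Na+].[O-]C(=O)CCCCCCCCCCCCCC=P(c1ccccc1)(c1ccccc1)c1ccccc1
F8 | step 1 | 16-methylheptadec-15-enoic acid | CC(C)=CCCCCCCCCCCCCCC(=O)O
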